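**Plan**
- Retrosynthesis first removes three O‑methyl groups, then opens ring B at C6'–C5' and C3'–C4'. Its carbons C3', C2', C1', C6' with their substituents are the C3–C6 diene of a 3,6‑dimethyl‑4‑oxy‑2‑pyrone‑5‑carboxylate, and C5', C4' are the Cl–CH=C(OMe)2 pair; the lactone O–C(=O) bridge leaves as CO2.
- The pyrone is cut at O1–C2 and C4–C5 into an aryl acetoacetate and methylmalonyl dichloride. The depside ester bond is the ester of that acetoacetate and goes back to methyl atrarate and acetylketene.
- Forward: ring A is purchased; acetoacetylation at 4‑OH, pyrone annulation and double O‑methylation follow. Ring B then arises from the pyrone by cycloaddition, loss of CO2 and loss of methanol with chlorine already in place, and global O‑demethylation ends the route.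
- Stereochemistry: the target has no stereocentre. Only regiochemistry matters (site of acetoacetylation, O‑methylation of the pyrone, orientation of the ketene acetal).

Key step: step 6

Remark: the free 2‑OH of ring A is carried as a methyl ether through the cycloaddition because ketene acetals add O–H bonds; intermediates 11 and 12 are racemic diastereomer mixtures whose stereocentres vanish on aromatisation, so their SMILES carry no configuration.

**Step 1**
Reactants: 1 methyl atrarate (methyl 2,4‑dihydroxy‑3,6‑dimethylbenzoate); 2 2,2,6‑trimethyl‑4H‑1,3‑dioxin‑4‑one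
Product: 4 methyl 2‑hydroxy‑3,6‑dimethyl‑4‑[(3‑oxobutanoyl)oxy]benzoate, via acetylketene 3 (not isolated)
Conditions: 2 (1.3 equiv), xylene, 140 °C, acetone distilled off
Reagents that add atoms: none
Why: Retro‑[4+2] thermolysis of the dioxinone releases acetylketene, which acetoacetylates the free 4‑OH (acylketene trapping by a phenol), while the 2‑OH is hydrogen‑bonded to the ester carbonyl and flanked on both sides and should stay unacylated.

**Step 2**
Reactants: 5 methylmalonic acid
Product: 6 methylmalonyl dichloride (2‑methylpropanedioyl dichloride)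
Conditions: SOCl2 (3 equiv), neat, 50 → 75 °C; distillation at reduced pressure
Reagents that add atoms: thionyl chloride, ClS(Cl)=O
Why: Acyl chloride formation from a malonic acid with thionyl chloride is standard, and the volatile by‑products leave a distillable diacid chloride.

**Step 3**
Reactants: 4 methyl 2‑hydroxy‑3,6‑dimethyl‑4‑[(3‑oxobutanoyl)oxy]benzoate; 6 methylmalonyl dichloride
Product: 7 3‑hydroxy‑4‑(methoxycarbonyl)‑2,5‑dimethylphenyl 4‑hydroxy‑3,6‑dimethyl‑2‑oxo‑2H‑pyran‑5‑carboxylate
Conditions: 6 (1.2 equiv), ClCH2CH2Cl, 20 → 65 °C, slow N2 stream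
Reagents that add atoms: none
Why: Pyrone annulation of a β‑keto ester with a malonyl dichloride: the enol of 4 is acylated at its central carbon and at the ketone oxygen by the two acid chloride groups, closing the 4‑hydroxy‑2‑pyrone with the aryl ester at C5, and without base the chelated ring‑A phenol should not compete.

**Step 4**
Reactants: 7 3‑hydroxy‑4‑(methoxycarbonyl)‑2,5‑dimethylphenyl 4‑hydroxy‑3,6‑dimethyl‑2‑oxo‑2H‑pyran‑5‑carboxylate
Product: 8 3‑methoxy‑4‑(methoxycarbonyl)‑2,5‑dimethylphenyl 4‑methoxy‑3,6‑dimethyl‑2‑oxo‑2H‑pyran‑5‑carboxylate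
Conditions: Me2SO4 (3.5 equiv), K2CO3 (4 equiv), acetone, reflux
Reagents that add atoms: dimethyl sulfate, COS(=O)(=O)OC
Why: O‑alkylation with a hard electrophile (Williamson ether synthesis) should turn the 4‑hydroxy‑2‑pyrone into the 4‑methoxy‑2‑pyrone and, more slowly, cap the chelated ring‑A phenol, which must not be free when the ketene acetal is present.

**Step 5**
Reactants: 9 2‑chloro‑1,1,1‑trimethoxyethane
Product: 10 chloroketene dimethyl acetal (2‑chloro‑1,1‑dimethoxyethene)
Conditions: iPr2NEt (1.3 equiv), Me3SiOTf (1.05 equiv, slow addition), CH2Cl2, −20 → 20 °C; pentane, decantation from the ammonium salt, distillation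
Reagents that add atoms: none
Why: The silyl triflate abstracts one methoxy group to give a dialkoxycarbenium ion whose acidified CHCl hydrogen is removed by the hindered amine (1,2‑elimination of methanol from an orthoester to a ketene acetal), and the non‑aqueous work‑up protects the acid‑sensitive product.

**Step 6**
Reactants: 8 3‑methoxy‑4‑(methoxycarbonyl)‑2,5‑dimethylphenyl 4‑methoxy‑3,6‑dimethyl‑2‑oxo‑2H‑pyran‑5‑carboxylate; 10 chloroketene dimethyl acetal
Product: 13 3‑methoxy‑4‑(methoxycarbonyl)‑2,5‑dimethylphenyl 5‑chloro‑2,4‑dimethoxy‑3,6‑dimethylbenzoate, via bridged bicyclic lactone 11 (not isolated), via chlorocyclohexadiene ketal 12 (not isolated)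
Conditions: 10 (5 equiv, two portions), 2,6‑di‑tert‑butylpyridine (0.1 equiv), mesitylene, sealed tube, 150 °C
Reagents that add atoms: none
Why: The electron‑poor diene of 8 (pyrone C3=C4–C5=C6, lowered by the lactone carbonyl and the C5 ester) and the electron‑rich alkene of 10 should combine in an inverse‑electron‑demand Diels–Alder reaction, probably asynchronous, the CHCl carbon bonding to pyrone C6 (new C6'–C5') and the acetal carbon to C3 (new C3'–C4'). The bridged lactone 11 then loses carbon dioxide by retro‑[4+2] cleavage, and diene 12 aromatises by 1,2‑elimination of methanol, the only elimination open to it because the acetal carbon carries no hydrogen, so chlorine stays on C5'. The closest known reaction is the benzannulation of 2‑pyrone‑5‑carboxylates (coumalates) with ketene acetals. Ring B closes as a six‑membered carbocycle in an intermolecular [4+2] cycloaddition in which both new bonds lie in the ring. The stereocentres of 11 and 12 are transient and are erased on aromatisation, so no stereocontrol is required. The step needs a single orientation of the dienophile, secured because C6 is the β‑carbon of the C5 acrylate unit and the vinylogous acceptor of the lactone while the CHCl carbon is the nucleophilic end of 10; the 4‑methoxy donor and the two flanking methyl groups slow the reaction, hence heat, excess 10 and a trace of hindered base against acid‑induced oligomerisation.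

**Step 7**
Reactants: 13 3‑methoxy‑4‑(methoxycarbonyl)‑2,5‑dimethylphenyl 5‑chloro‑2,4‑dimethoxy‑3,6‑dimethylbenzoate
Product: 14 3‑hydroxy‑4‑(methoxycarbonyl)‑2,5‑dimethylphenyl 5‑chloro‑2,4‑dihydroxy‑3,6‑dimethylbenzoate (CNP0106652.0)
Conditions: BBr3 (6 equiv), CH2Cl2, −78 → 0 °C; ice water
Reagents that add atoms: none
Why: Aryl methyl ether cleavage by boron tribromide: the two ethers ortho to ester carbonyls should cleave fast through six‑membered boron chelates, the 4'‑ether is twisted out of conjugation by its chlorine and methyl neighbours and so binds boron readily, and the methyl ester and the doubly ortho‑substituted aryl ester should survive at or below 0 °C.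

**Compound list**
1 | methyl atrarate (methyl 2,4‑dihydroxy‑3,6‑dimethylbenzoate) | COC(=O)c1c(C)cc(O)c(C)c1O | starting material
2 | 2,2,6‑trimethyl‑4H‑1,3‑dioxin‑4‑one | CC1=CC(=O)OC(C)(C)O1 | starting material
3 | acetylketene | CC(=O)C=C=O | intermediate
4 | methyl 2‑hydroxy‑3,6‑dimethyl‑4‑[(3‑oxobutanoyl)oxy]benzoate | COC(=O)c1c(C)cc(OC(=O)CC(C)=O)c(C)c1O | intermediate
5 | methylmalonic acid | CC(C(=O)O)C(=O)O | starting material
6 | methylmalonyl dichloride | CC(C(=O)Cl)C(=O)Cl | intermediate
7 | 3‑hydroxy‑4‑(methoxycarbonyl)‑2,5‑dimethylphenyl 4‑hydroxy‑3,6‑dimethyl‑2‑oxo‑2H‑pyran‑5‑carboxylate | COC(=O)c1c(C)cc(OC(=O)C2=C(C)OC(=O)C(C)=C2O)c(C)c1O | intermediate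
8 | 3‑methoxy‑4‑(methoxycarbonyl)‑2,5‑dimethylphenyl 4‑methoxy‑3,6‑dimethyl‑2‑oxo‑2H‑pyran‑5‑carboxylate | COC(=O)c1c(C)cc(OC(=O)C2=C(C)OC(=O)C(C)=C2OC)c(C)c1OC | intermediate
9 | 2‑chloro‑1,1,1‑trimethoxyethane | COC(CCl)(OC)OC | starting material
10 | chloroketene dimethyl acetal (2‑chloro‑1,1‑dimethoxyethene) | COC(OC)=CCl | intermediate
11 | 3‑methoxy‑4‑(methoxycarbonyl)‑2,5‑dimethylphenyl 7‑chloro‑5,8,8‑trimethoxy‑1,4‑dimethyl‑3‑oxo‑2‑oxabicyclo[2.2.2]oct‑5‑ene‑6‑carboxylate (racemic, diastereomer mixture) | COC(=O)c1c(C)cc(OC(=O)C2=C(OC)C3(C)C(=O)OC2(C)C(Cl)C3(OC)OC)c(C)c1OC | intermediate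
12 | 3‑methoxy‑4‑(methoxycarbonyl)‑2,5‑dimethylphenyl 3‑chloro‑4,4,6‑trimethoxy‑2,5‑dimethylcyclohexa‑1,5‑diene‑1‑carboxylate (racemic) | COC(=O)c1c(C)cc(OC(=O)C2=C(C)C(Cl)C(OC)(OC)C(C)=C2OC)c(C)c1OC | intermediate
13 | 3‑methoxy‑4‑(methoxycarbonyl)‑2,5‑dimethylphenyl 5‑chloro‑2,4‑dimethoxy‑3,6‑dimethylbenzoate | COC(=O)c1c(C)cc(OC(=O)c2c(C)c(Cl)c(OC)c(C)c2OC)c(C)c1OC | intermediate
14 | 3‑hydroxy‑4‑(methoxycarbonyl)‑2,5‑dimethylphenyl 5‑chloro‑2,4‑dihydroxy‑3,6‑dimethylbenzoate (CNP0106652.0) | COC(=O)c1c(C)cc(OC(=O)c2c(C)c(Cl)c(O)c(C)c2O)c(C)c1O | target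

**Step count**
Total steps: 7. Longest linear sequence: 5 steps (steps 1, 3, 4, 6, 7 from methyl atrarate); steps 2 and 5 prepare the two reagents.

**Steps most likely to fail**

Step 6. The diene carries a 4‑methoxy donor and methyl groups at both termini, so cycloaddition may be slower than thermal decay or oligomerisation of the ketene acetal. In that case ring B would be taken from the aromatic pool. The fallback sets out from 1. Chlorination at its only free ring position (SO2Cl2, Et2O, 0 °C) would give methyl 5‑chloro‑2,4‑dihydroxy‑3,6‑dimethylbenzoate F1. Exhaustive methylation (Me2SO4, K2CO3, acetone, reflux) would give methyl 5‑chloro‑2,4‑dimethoxy‑3,6‑dimethylbenzoate F2. Saponification of the hindered ester (KOH, aqueous DMSO, 90 °C) would give 5‑chloro‑2,4‑dimethoxy‑3,6‑dimethylbenzoic acid F3. Condensation of this acid with a second portion of 1 by the trifluoroacetic anhydride mixed‑anhydride method (toluene, 20 °C), selective for the non‑chelated 4‑OH, would give 3‑hydroxy‑4‑(methoxycarbonyl)‑2,5‑dimethylphenyl 5‑chloro‑2,4‑dimethoxy‑3,6‑dimethylbenzoate F4. Demethylation of that depside with BBr3 under the conditions of step 7 comes back to the route at 14.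

Step 3. The one‑pot annulation may be diverted by acylation of the enol through oxygen at both acid chloride ends, by ketene‑type oligomerisation of the diacid chloride, or by attack on the ring‑A phenol. The two ring bonds would then be made one at a time. The fallback sets out from 4. Magnesium‑enolate C‑acylation (MgCl2, pyridine, CH2Cl2, 0 °C) with ethyl 3‑chloro‑2‑methyl‑3‑oxopropanoate would give the triacylmethane 3‑hydroxy‑4‑(methoxycarbonyl)‑2,5‑dimethylphenyl 2‑acetyl‑5‑ethoxy‑4‑methyl‑3,5‑dioxopentanoate F5 (enolised, racemic). Acid‑catalysed lactonisation of its acetyl enol onto the ethyl ester (p‑toluenesulfonic acid, toluene, reflux, ethanol removed) comes back to the route at 7.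

Step 7. Once the ring‑A ether is cleaved, the boron chelate next to the methyl ester may activate the ester methyl toward bromide, and the hindered 4'‑ether may cleave only under conditions that also take that methyl group. Selective cleavage would then be given up. The fallback sets out from 13. Exhaustive dealkylation (BBr3, CH2Cl2, 20 °C, prolonged) would give 4‑[(5‑chloro‑2,4‑dihydroxy‑3,6‑dimethylbenzoyl)oxy]‑2‑hydroxy‑3,6‑dimethylbenzoic acid F6. The carboxyl group alone would be re‑methylated (MeI, KHCO3, DMF, 20 °C), hydrogencarbonate being too weak a base to alkylate the phenols, which comes back to the route at 14.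

**Further compounds**
F1 | step 6 | methyl 5‑chloro‑2,4‑dihydroxy‑3,6‑dimethylbenzoate | COC(=O)c1c(C)c(Cl)c(O)c(C)c1O
F2 | step 6 | methyl 5‑chloro‑2,4‑dimethoxy‑3,6‑dimethylbenzoate | COC(=O)c1c(C)c(Cl)c(OC)c(C)c1OC
F3 | step 6 | 5‑chloro‑2,4‑dimethoxy‑3,6‑dimethylbenzoic acid | OC(=O)c1c(C)c(Cl)c(OC)c(C)c1OC
F4 | step 6 | 3‑hydroxy‑4‑(methoxycarbonyl)‑2,5‑dimethylphenyl 5‑chloro‑2,4‑dimethoxy‑3,6‑dimethylbenzoate | COC(=O)c1c(C)cc(OC(=O)c2c(C)c(Cl)c(OC)c(C)c2OC)c(C)c1O
F5 | step 3 | 3‑hydroxy‑4‑(methoxycarbonyl)‑2,5‑dimethylphenyl 2‑acetyl‑5‑ethoxy‑4‑methyl‑3,5‑dioxopentanoate | CCOC(=O)C(C)C(=O)C(C(C)=O)C(=O)Oc1cc(C)c(C(=O)OC)c(O)c1C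
F6 | step 7 | 4‑[(5‑chloro‑2,4‑dihydroxy‑3,6‑dimethylbenzoyl)oxy]‑2‑hydroxy‑3,6‑dimethylbenzoic acid | OC(=O)c1c(C)cc(OC(=O)c2c(C)c(Cl)c(O)c(C)c2O)c(C)c1O
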